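The numbers in the tables are simulated for substances that don't exist, noise included.

40.0% of the oak run's starting material is what stands between it and the larch run: once the oak run has turned that share into target, it holds 0.0600 M of starting material and 0.160 M of partner, which is the charge of the larch run. This is the same-excess test of reaction progress analysis. Read between its last two readings, the oak run reaches that share at 4.24 min, and we call this the catch-up time: the clock offset that should lay the larch run on the oak run.

| flask | starting material | partner | catalyst | target | time |
|---|---|---|---|---|---|
| oak | 0.100 M | 0.200 M | 0.00800 M |  |  |
| larch | 0.0600 M | 0.160 M | 0.00800 M |  |  |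
| maple | 0.100 M | 0.200 M | 0.00800 M | 0.0300 M |  |
| ash | 0.100 M | 0.200 M | 0.0120 M |  |  |
| birch | 0.100 M | 0.200 M | 0.00800 M |  | 13 min |

| run | time / min | [target] / M |
|---|---|---|
| oak run | 0.40 | 0.0050 |
| oak run | 1.2 | 0.0136 |
| oak run | 2.3 | 0.0242 |
| oak run | 3.7 | 0.0359 |
| oak run | 5.3 | 0.0480 |
| larch run | 0.40 | 0.0031 |
| larch run | 1.2 | 0.0083 |
| larch run | 2.3 | 0.0160 |
| larch run | 3.7 | 0.0233 |
| larch run | 5.3 | 0.0314 |
| maple run | 0.40 | 0.0343 |
| maple run | 1.2 | 0.0434 |
| maple run | 2.3 | 0.0539 |
| maple run | 3.7 | 0.0661 |
| maple run | 5.3 | 0.0782 |
| ash run | 0.40 | 0.0067 |
| ash run | 1.2 | 0.0192 |
| ash run | 2.3 | 0.0337 |
| ash run | 3.7 | 0.0501 |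
| ash run | 5.3 | 0.0644 |

(scatter of a reading: 3 × 10⁻⁴ M)

- order of the initial rate in [catalyst], near the charge of the oak run, the rate being that where two percent of its starting material are target
- the larch run starts with 0.0400 M less of starting material and of partner than the oak run, and with no target. Compared where both hold the same amount of starting material, once fifteen percent of what the larch run was charged with has turned into target, is the larch run faster, slower or alike (within a tenth)?
- target in the birch run at 13 min, as a share of the starting material charged

- Overall: starting material + partner -> target, with catalyst as catalyst.
- Constant volume, constant temperature.
- The analysis sees a species whether free or bound.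
- An order is taken over about fifteen percent of the charge, up and down.

We turn the question round. For the larch run to part from the oak run by more than a tenth, the target already made or the age of the catalyst would have to move the rate by that much, since these are what still differ between the two flasks at equal starting material. Target shows no such effect in the maple run, whose gain by 5.3 min is 1.00 of the oak run's although it was charged with target equal to 30.0% of its starting material. For age, the oak run, past its catch-up time for part of the span, loses 0.131 min⁻¹ of what it holds between 3.7 min and 5.3 min, and the larch run, with fresh catalyst, loses 0.135 min⁻¹ over its first 2.3 min, a span of starting material that overlaps the oak run's without matching it. These differ by 3.14%, less than the tenth, though scatter puts about 3.51% on the oak figure. So we say alike.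

Then the birch run, which has the oak charge, can borrow the larch run's later life. The last larch reading, with starting material left equal to 28.6% of the birch charge of it, we place at 9.54 min on the birch clock. Carrying on for the remaining 3.46 min at the larch run's last loss of 0.156 min⁻¹ gives 83.3% as target. From the ash and oak readings at 1.2 min we read a catalyst order of 0.931.

The forecast gave 0.95, alike and 83%, on the ground that “Larch has the same excess as oak, so at equal A it overlays oak”. The flask gives an order of 1.0, alike and 84.3%.

    catalyst + starting material + partner → target + catalyst (1524 L² mol⁻² min⁻¹)
    2 starting material ⇌ idle substrate dimer, settled at all times (130.0 L mol⁻¹)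
    2 partner ⇌ idle reagent dimer, settled at all times (25.20 L mol⁻¹)

In the ash run, the step joining catalyst, starting material and partner ran with 1.50 times the oak run's catalyst, and the catch-up time divided by that factor is 2.83 min, while the ash readings pass the same 40.0% of the charge at 2.84 min. In the birch run that step ran for 13 min, 8.76 min of them past the catch-up time, beside both dimers in balance, while the free share of the starting material still present, the rest being held as idle substrate dimer, rose from 17.8% at the start to 38.7% at 13 min, when 84.3% of the charge was target.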